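**Retrosynthetic overview**
- Glisoflavone is reached by removing three MOM ethers (O7, O3', O4'). The C5'–prenyl bond comes from a Stille coupling of an aryl bromide, and the O5–CH3 bond from methylation of the only hydroxyl left free after MOM protection.
- The pyranone ring C is cut at C4–C4a, C2–C3 and O1–C2 into phloroglucinol, a bromocatechol acetic acid and the formyl carbon of DMF. Ring C is the only ring built (rings A and B are bought) and it is closed in one flask.
- The strategy rests on ring A (C4a, C5, C6, C7, C8, C8a carrying O5, O7 and O1), which is a phloroglucinol pattern. Its three CH positions are equivalent for acylation, and after closure only the C5–OH is chelated to the C4 carbonyl, which marks it for the late O-methylation.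
- Bromine at C5' stands in for the prenyl chain during the Lewis-acid steps. The acid is made from homovanillic acid by bromination ortho to the phenol and O-demethylation.

Key step: step 3

Remark: the target has no stereocentre and no stereogenic double bond, so it is achiral and no step has to control configuration.

**Step 1**
Reactants: 1 homovanillic acid (4-hydroxy-3-methoxyphenylacetic acid)
Product: 2 2-(3-bromo-4-hydroxy-5-methoxyphenyl)acetic acid
Conditions: Br2 (1.05 equiv), AcOH, 15 °C to rt
Reagents that add atoms: bromine, BrBr
Why: Electrophilic aromatic bromination in which the free 4-OH is the dominant director and its para position is blocked by the CH2CO2H group, so bromine should enter ortho to the hydroxyl (C5) as with other 4-substituted guaiacols, one equivalent of Br2 limiting over-bromination.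

**Step 2**
Reactants: 2 2-(3-bromo-4-hydroxy-5-methoxyphenyl)acetic acid
Product: 3 2-(3-bromo-4,5-dihydroxyphenyl)acetic acid
Conditions: BBr3 (3.5 equiv), CH2Cl2, −78 °C to rt; then H2O
Reagents that add atoms: none
Why: BBr3 aryl methyl ether cleavage, in which boron coordinates the methoxy oxygen and bromide removes the methyl group by SN2, should leave the aryl bromide, the benzylic CH2 and (after hydrolysis of the acyloxyborane) the carboxylic acid intact.

**Step 3**
Reactants: 3 2-(3-bromo-4,5-dihydroxyphenyl)acetic acid; 4 phloroglucinol (anhydrous); 5 N,N-dimethylformamide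
Product: 8 3-(3-bromo-4,5-dihydroxyphenyl)-5,7-dihydroxychromen-4-one, via deoxybenzoin 6 (not isolated), via enaminone 7 (not isolated)
Conditions: BF3·OEt2 (neat), 85 °C, N2; then 5, MsCl, 50 to 80 °C; aq NaOAc work-up
Reagents that add atoms: none
Why: BF3 turns acid 3 into an acylating species (acyloxyborane/acylium) that C-acylates phloroglucinol 4 in a Friedel–Crafts reaction (C4a–C4) to give deoxybenzoin 6, held as its boron chelate; the iminium salt formed from DMF and MsCl then attacks the enolised benzylic carbon (C2–C3) to give enaminone 7, an ortho-hydroxyl adds to its iminium carbon (O1–C2), and loss of dimethylamine completes the pyranone. The closest known reaction type is the one-flask BF3 acylation of polyphenols with arylacetic acids followed by DMF/MsCl ring closure to isoflavones. Ring C closes by 6-exo-trig attack of the phenol oxygen on the C=N+ carbon, followed by elimination. No stereocentre is formed. The step needs acylation on 4 and not on the bromocatechol ring, which the far higher nucleophilicity of phloroglucinol should secure, and a single acylation site, which its threefold symmetry guarantees; the two ortho-hydroxyls of 6 are equivalent, so either closes to the same product. The catechol and 7-OH may be transiently boron-bound or O-formylated and should be released in the aqueous work-up, and the C–Br bond is inert to these conditions.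

**Step 4**
Reactants: 8 3-(3-bromo-4,5-dihydroxyphenyl)-5,7-dihydroxychromen-4-one
Product: 9 3-[3-bromo-4,5-bis(methoxymethoxy)phenyl]-5-hydroxy-7-(methoxymethoxy)chromen-4-one
Conditions: MOMCl (3.3 equiv), i-Pr2NEt (4 equiv), DMF–CH2Cl2, 0 °C to rt
Reagents that add atoms: chloromethyl methyl ether, COCCl
Why: Amine-base O-alkylation (MOM ether formation) should take the three unchelated phenols, whereas the 5-OH is hydrogen-bonded to C4=O and is not alkylated by MOMCl under these conditions, so it should remain free.

**Step 5**
Reactants: 9 3-[3-bromo-4,5-bis(methoxymethoxy)phenyl]-5-hydroxy-7-(methoxymethoxy)chromen-4-one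
Product: 10 3-[3-bromo-4,5-bis(methoxymethoxy)phenyl]-5-methoxy-7-(methoxymethoxy)chromen-4-one
Conditions: MeI (excess), K2CO3, DMF, 40 °C
Reagents that add atoms: iodomethane, CI
Why: Williamson etherification, in which carbonate in a dipolar aprotic solvent deprotonates the chelated 5-OH (the only hydroxyl left) and excess MeI methylates it, while the MOM ethers, the aryl bromide and the chromone ring are stable to the mildly basic, anhydrous conditions.

**Step 6**
Reactants: 10 3-[3-bromo-4,5-bis(methoxymethoxy)phenyl]-5-methoxy-7-(methoxymethoxy)chromen-4-one; 11 tributyl(3-methylbut-2-enyl)stannane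
Product: 12 3-[3,4-bis(methoxymethoxy)-5-(3-methylbut-2-enyl)phenyl]-5-methoxy-7-(methoxymethoxy)chromen-4-one
Conditions: Pd(PPh3)4 (10 mol %), DMF, 100 °C, degassed
Reagents that add atoms: none
Why: Stille coupling, in which oxidative addition of Pd(0) into the C5'–Br bond, transmetalation from the allylic stannane and reductive elimination at the unsubstituted terminus of the prenyl–palladium species should give the linear 3-methylbut-2-enyl arene under neutral conditions that leave the MOM ethers and the chromone untouched.

**Step 7**
Reactants: 12 3-[3,4-bis(methoxymethoxy)-5-(3-methylbut-2-enyl)phenyl]-5-methoxy-7-(methoxymethoxy)chromen-4-one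
Product: 13 glisoflavone, 3-[3,4-dihydroxy-5-(3-methylbut-2-enyl)phenyl]-7-hydroxy-5-methoxychromen-4-one
Conditions: HCl (conc., few equiv), MeOH, rt to 40 °C, stopped at full conversion
Reagents that add atoms: none
Why: Acid-catalysed acetal cleavage (transacetalisation to dimethoxymethane in methanol) should remove the three MOM ethers under conditions mild enough for the O5 methyl ether and, with monitoring, the prenyl double bond to survive.

**Compound list**
1 | homovanillic acid (4-hydroxy-3-methoxyphenylacetic acid) | COc1cc(CC(=O)O)ccc1O | starting material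
2 | 2-(3-bromo-4-hydroxy-5-methoxyphenyl)acetic acid | COc1cc(CC(=O)O)cc(Br)c1O | intermediate
3 | 2-(3-bromo-4,5-dihydroxyphenyl)acetic acid | OC(=O)Cc1cc(O)c(O)c(Br)c1 | intermediate
4 | phloroglucinol (benzene-1,3,5-triol) | Oc1cc(O)cc(O)c1 | starting material
5 | N,N-dimethylformamide | CN(C)C=O | starting material
6 | 2-(3-bromo-4,5-dihydroxyphenyl)-1-(2,4,6-trihydroxyphenyl)ethan-1-one (deoxybenzoin, not isolated) | O=C(Cc1cc(O)c(O)c(Br)c1)c1c(O)cc(O)cc1O | intermediate
7 | 2-(3-bromo-4,5-dihydroxyphenyl)-3-(dimethylamino)-1-(2,4,6-trihydroxyphenyl)prop-2-en-1-one (enaminone, not isolated, olefin geometry immaterial) | CN(C)C=C(C(=O)c1c(O)cc(O)cc1O)c1cc(O)c(O)c(Br)c1 | intermediate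
8 | 3-(3-bromo-4,5-dihydroxyphenyl)-5,7-dihydroxychromen-4-one | Oc1cc(O)c2c(c1)occ(-c1cc(O)c(O)c(Br)c1)c2=O | intermediate
9 | 3-[3-bromo-4,5-bis(methoxymethoxy)phenyl]-5-hydroxy-7-(methoxymethoxy)chromen-4-one | COCOc1cc(O)c2c(c1)occ(-c1cc(OCOC)c(OCOC)c(Br)c1)c2=O | intermediate
10 | 3-[3-bromo-4,5-bis(methoxymethoxy)phenyl]-5-methoxy-7-(methoxymethoxy)chromen-4-one | COCOc1cc(OC)c2c(c1)occ(-c1cc(OCOC)c(OCOC)c(Br)c1)c2=O | intermediate
11 | tributyl(3-methylbut-2-enyl)stannane | CCCC[Sn](CCCC)(CCCC)CC=C(C)C | starting material
12 | 3-[3,4-bis(methoxymethoxy)-5-(3-methylbut-2-enyl)phenyl]-5-methoxy-7-(methoxymethoxy)chromen-4-one | COCOc1cc(OC)c2c(c1)occ(-c1cc(OCOC)c(OCOC)c(CC=C(C)C)c1)c2=O | intermediate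
13 | glisoflavone, 3-[3,4-dihydroxy-5-(3-methylbut-2-enyl)phenyl]-7-hydroxy-5-methoxychromen-4-one | COc1cc(O)cc2occ(-c3cc(O)c(O)c(CC=C(C)C)c3)c(=O)c12 | target

**Step count**
Total steps: 7. Longest linear sequence: 7 steps (1 to 13).

**Steps most likely to fail**

Step 3 (key step). The free catechol of 3 may be tied up by boron and compete for the formylating reagent (O-formylation, O-sulfonylation). Acylation could then stall, or the annulation could give mixtures that do not hydrolyse cleanly. The fallback sets out from 2 and keeps the B ring masked as a guaiacol through the annulation. Acid 2, phloroglucinol 4 and DMF 5 are taken through the same BF3·OEt2, then DMF/MsCl sequence. This should pass through the deoxybenzoin 2-(3-bromo-4-hydroxy-5-methoxyphenyl)-1-(2,4,6-trihydroxyphenyl)ethan-1-one F1 and the enaminone 2-(3-bromo-4-hydroxy-5-methoxyphenyl)-3-(dimethylamino)-1-(2,4,6-trihydroxyphenyl)prop-2-en-1-one F2 (neither isolated) to the isoflavone 3-(3-bromo-4-hydroxy-5-methoxyphenyl)-5,7-dihydroxychromen-4-one F3. BBr3 in CH2Cl2 then cleaves the B-ring methyl ether, and the route is rejoined at 8.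

Step 6. Oxidative addition into the electron-rich, ortho-oxygenated aryl bromide may be slow, leaving time for protodestannylation of 11. Allylic transposition at palladium could also deliver the branched 1,1-dimethylallyl isomer. The fallback sets out from 10 and installs the chain in two stages. Stille coupling with allyltributylstannane (Pd(PPh3)4, DMF, 100 °C), which has no regiochemical ambiguity, should give 3-[3,4-bis(methoxymethoxy)-5-(prop-2-enyl)phenyl]-5-methoxy-7-(methoxymethoxy)chromen-4-one F4. Olefin cross-metathesis with excess 2-methylbut-2-ene (Grubbs second-generation catalyst, CH2Cl2, 40 °C) then converts the allyl into the prenyl group, and the route is rejoined at 12.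

Step 7. During MOM cleavage the freed 4'-OH may add across the neighbouring prenyl double bond under acid catalysis (closure to a dimethylchroman), or HCl/MeOH may add to the olefin before the last MOM group is gone. The fallback sets out from 10 and changes to base-labile protection before the olefin is introduced. HCl in MeOH removes the MOM groups from the bromide to give 3-(3-bromo-4,5-dihydroxyphenyl)-7-hydroxy-5-methoxychromen-4-one F5. Ac2O/pyridine should give the triacetate 3-(3,4-diacetoxy-5-bromophenyl)-5-methoxy-4-oxochromen-7-yl acetate F6. Stille coupling with 11 under the step 6 conditions should give 3-[3,4-diacetoxy-5-(3-methylbut-2-enyl)phenyl]-5-methoxy-4-oxochromen-7-yl acetate F7. Brief methanolysis (catalytic K2CO3, MeOH, 0 °C, argon) then releases the phenols without acid, and the route is rejoined at 13.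

**Further compounds**
F1 | step 3 | 2-(3-bromo-4-hydroxy-5-methoxyphenyl)-1-(2,4,6-trihydroxyphenyl)ethan-1-one | COc1cc(CC(=O)c2c(O)cc(O)cc2O)cc(Br)c1O
F2 | step 3 | 2-(3-bromo-4-hydroxy-5-methoxyphenyl)-3-(dimethylamino)-1-(2,4,6-trihydroxyphenyl)prop-2-en-1-one | CN(C)C=C(C(=O)c1c(O)cc(O)cc1O)c1cc(OC)c(O)c(Br)c1
F3 | step 3 | 3-(3-bromo-4-hydroxy-5-methoxyphenyl)-5,7-dihydroxychromen-4-one | COc1cc(-c2coc3cc(O)cc(O)c3c2=O)cc(Br)c1O
F4 | step 6 | 3-[3,4-bis(methoxymethoxy)-5-(prop-2-enyl)phenyl]-5-methoxy-7-(methoxymethoxy)chromen-4-one | COCOc1cc(OC)c2c(c1)occ(-c1cc(OCOC)c(OCOC)c(CC=C)c1)c2=O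
F5 | step 7 | 3-(3-bromo-4,5-dihydroxyphenyl)-7-hydroxy-5-methoxychromen-4-one | COc1cc(O)cc2occ(-c3cc(O)c(O)c(Br)c3)c(=O)c12
F6 | step 7 | 3-(3,4-diacetoxy-5-bromophenyl)-5-methoxy-4-oxochromen-7-yl acetate | COc1cc(OC(C)=O)cc2occ(-c3cc(OC(C)=O)c(OC(C)=O)c(Br)c3)c(=O)c12
F7 | step 7 | 3-[3,4-diacetoxy-5-(3-methylbut-2-enyl)phenyl]-5-methoxy-4-oxochromen-7-yl acetate | COc1cc(OC(C)=O)cc2occ(-c3cc(OC(C)=O)c(OC(C)=O)c(CC=C(C)C)c3)c(=O)c12
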